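**Retrosynthetic overview** (target numbered as bicyclo[3.2.1]oct-2-ene: C1 allyl bridgehead, C2=C3(OMe), C4 CH–OAc, C5 OMe bridgehead, C6 aryl, C7 methyl, C8 C=O)
1. Endgame: acetate 20 ⇐ endo alcohol 19 ⇐ (hydride to the exo face of C4=O) methoxy-enedione 18 ⇐ diosphenol 17 ⇐ (Rubottom oxidation, then oxidation) bridged silyl enol ether 14.
2. Key disconnection: the C3–C4 bond, made as the C=C bond of a silyl enol ether (C4 at ketone level), by ring-rearrangement metathesis of the gem-diallyl cyclopentanone 12 through its spirocyclopentene 13.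
3. Enabling feature: C1 is a quaternary α-carbon of the five-membered ring C1–C8–C5–C6–C7. In 12 it carries two identical allyl arms and is not a stereocentre; the C5 silyloxyvinyl arm can reach only the arm cis to it, which becomes C2–C3, while the other arm stays as the allyl group.
4. 12 ⇐ C-acetylation, hydroxylation anti to aryl, O-methylation and enol silylation of gem-diallyl ketone 8 ⇐ Me2CuLi/allyl iodide on 2-allyl-4-arylcyclopentenone 6 ⇐ (iodination/Stille, elimination, Cu-catalysed aryl addition) (R)-4-silyloxycyclopentenone 1.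
5. Ring order: the cyclopentanone comes from 1; the six-membered ring, and with it the bicycle, is closed last (step 10).

Key step: step 10

Assumption: (3,4,5-trimethoxyphenyl)magnesium bromide (2) is used as the commercial THF solution; the 1,3-diketone 9 is drawn as the diketo form although it should be largely enolised and a mixture at C2.

**Step 1**
Reactants: 1 (R)-4-[(tert-butyldimethylsilyl)oxy]cyclopent-2-en-1-one; 2 (3,4,5-trimethoxyphenyl)magnesium bromide
Product: 3 (3S,4R)-4-[(tert-butyldimethylsilyl)oxy]-3-(3,4,5-trimethoxyphenyl)cyclopentan-1-one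
Conditions: CuBr·SMe2 (10 mol%), THF, −78 → −40 °C; cold aqueous quench
Reagents that add atoms: none
Why: Copper-catalysed conjugate addition of the aryl Grignard reagent should occur anti to the C4 silyloxy group, so the aryl-bearing stereocentre is set trans to OTBS by the (R)-enone, and the cold quench prevents premature β-elimination.

**Step 2**
Reactants: 3 (3S,4R)-4-[(tert-butyldimethylsilyl)oxy]-3-(3,4,5-trimethoxyphenyl)cyclopentan-1-one
Product: 4 (R)-4-(3,4,5-trimethoxyphenyl)cyclopent-2-en-1-one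
Conditions: DBU (1.1 equiv), CH2Cl2, −20 → 0 °C, short contact time
Reagents that add atoms: none
Why: E1cB elimination of the β-silyloxy group through the C5 enolate should give the enone and leave the aryl-bearing stereocentre untouched if exposure to base is brief.

**Step 3**
Reactants: 4 (R)-4-(3,4,5-trimethoxyphenyl)cyclopent-2-en-1-one
Product: 5 (R)-2-iodo-4-(3,4,5-trimethoxyphenyl)cyclopent-2-en-1-one
Conditions: I2, pyridine, CH2Cl2, 0 °C → rt
Reagents that add atoms: iodine, II
Why: α-Iodination of the enone by the addition–iodination–elimination sequence (I2/pyridine) functionalises C2 only and is mild enough to leave C4 configurationally intact.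

**Step 4**
Reactants: 5 (R)-2-iodo-4-(3,4,5-trimethoxyphenyl)cyclopent-2-en-1-one
Product: 6 (R)-2-(prop-2-en-1-yl)-4-(3,4,5-trimethoxyphenyl)cyclopent-2-en-1-one
Conditions: allyltributylstannane, Pd2(dba)3 (2.5 mol%), AsPh3 (10 mol%), CuI (10 mol%), NMP, rt
Reagents that add atoms: allyltributylstannane, C=CC[Sn](CCCC)(CCCC)CCCC
Why: Stille coupling of an α-iodoenone with an allylstannane should proceed at room temperature and install the first allyl arm without touching the γ-stereocentre.

**Step 5**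
Reactants: 6 (R)-2-(prop-2-en-1-yl)-4-(3,4,5-trimethoxyphenyl)cyclopent-2-en-1-one
Product: 8 (3S,4R)-3-methyl-2,2-di(prop-2-en-1-yl)-4-(3,4,5-trimethoxyphenyl)cyclopentan-1-one, via lithium enolate 7 (not isolated)
Conditions: Me2CuLi (from MeLi and CuI), Et2O, −78 → −40 °C; then allyl iodide, HMPA, THF, −40 °C → rt
Reagents that add atoms: methyllithium, [Li]C; allyl iodide, C=CCI
Why: Gilman cuprate 1,4-addition should take place anti to the vicinal C4 aryl group (3,4-trans), and C-allylation of the regiodefined enolate makes C2 a non-stereogenic gem-diallyl carbon (tandem conjugate addition–enolate alkylation).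

**Step 6**
Reactants: 8 (3S,4R)-3-methyl-2,2-di(prop-2-en-1-yl)-4-(3,4,5-trimethoxyphenyl)cyclopentan-1-one
Product: 9 (3S,4S)-2-acetyl-4-methyl-5,5-di(prop-2-en-1-yl)-3-(3,4,5-trimethoxyphenyl)cyclopentan-1-one
Conditions: 1-acetylbenzotriazole, MgBr2·OEt2, i-Pr2NEt, CH2Cl2, rt
Reagents that add atoms: 1-acetyl-1H-benzotriazole, CC(=O)n1nnc2ccccc21
Why: Soft enolisation and C-acylation with an N-acylbenzotriazole (Claisen-type ketone acylation) can only occur at the single enolisable α-position, the CH2 next to the aryl-bearing carbon.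

**Step 7**
Reactants: 9 (3S,4S)-2-acetyl-4-methyl-5,5-di(prop-2-en-1-yl)-3-(3,4,5-trimethoxyphenyl)cyclopentan-1-one
Product: 10 (2S,3R,4S)-2-acetyl-2-hydroxy-4-methyl-5,5-di(prop-2-en-1-yl)-3-(3,4,5-trimethoxyphenyl)cyclopentan-1-one
Conditions: dimethyldioxirane (1.1 equiv, acetone), CH2Cl2, −40 → 0 °C
Reagents that add atoms: dimethyldioxirane, CC1(C)OO1
Why: Electrophilic α-hydroxylation of the enolised 1,3-diketone should deliver oxygen to the face of C2 anti to the vicinal aryl group, placing OH trans and acetyl cis to the aryl group, while the terminal alkenes react far more slowly.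

**Step 8**
Reactants: 10 (2S,3R,4S)-2-acetyl-2-hydroxy-4-methyl-5,5-di(prop-2-en-1-yl)-3-(3,4,5-trimethoxyphenyl)cyclopentan-1-one
Product: 11 (2S,3R,4S)-2-acetyl-2-methoxy-4-methyl-5,5-di(prop-2-en-1-yl)-3-(3,4,5-trimethoxyphenyl)cyclopentan-1-one
Conditions: MeOTf, 2,6-di-tert-butyl-4-methylpyridine, CH2Cl2, 0 °C → rt
Reagents that add atoms: methyl trifluoromethanesulfonate, COS(=O)(=O)C(F)(F)F
Why: O-Alkylation with the hard, non-basic MeOTf/hindered-pyridine pair methylates the tertiary alcohol without forming an alkoxide that could trigger retro-Claisen cleavage or an α-ketol shift.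

**Step 9**
Reactants: 11 (2S,3R,4S)-2-acetyl-2-methoxy-4-methyl-5,5-di(prop-2-en-1-yl)-3-(3,4,5-trimethoxyphenyl)cyclopentan-1-one
Product: 12 (2S,3R,4S)-2-methoxy-4-methyl-5,5-di(prop-2-en-1-yl)-2-{1-[(triethylsilyl)oxy]ethenyl}-3-(3,4,5-trimethoxyphenyl)cyclopentan-1-one
Conditions: TESOTf, Et3N, CH2Cl2, −78 → 0 °C
Reagents that add atoms: triethylsilyl trifluoromethanesulfonate, CC[Si](CC)(CC)OS(=O)(=O)C(F)(F)F
Why: Enol silylation (R3SiOTf/Et3N) can only occur at the acetyl methyl group because the ring ketone has no α-hydrogen, so the 2-silyloxy-1-alkene forms regiospecifically.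

**Step 10**
Reactants: 12 (2S,3R,4S)-2-methoxy-4-methyl-5,5-di(prop-2-en-1-yl)-2-{1-[(triethylsilyl)oxy]ethenyl}-3-(3,4,5-trimethoxyphenyl)cyclopentan-1-one
Product: 14 (1S,5R,6S,7R)-1-methoxy-6-methyl-5-(prop-2-en-1-yl)-2-[(triethylsilyl)oxy]-7-(3,4,5-trimethoxyphenyl)bicyclo[3.2.1]oct-2-en-8-one, via spirocyclopentene 13 (not isolated)
Conditions: Hoveyda–Grubbs II (2 × 7.5 mol%), ethylene (1 atm), PhMe (3 mM), 80 °C
Reagents that add atoms: none
Why: The Ru methylidene should first close the two geminal allyl groups to spirocyclopentene 13 with loss of ethylene, and under ethylene this ring reopens reversibly, placing the Ru alkylidene on either arm; the alkylidene on the arm cis to the C2 silyloxyvinyl group adds to that 1,1-disubstituted enol ether (Ru to the CH2 terminus), and cycloreversion forms the ring C=C bond and returns Ru=CH2 while the other arm is left as the allyl group. The closest known reaction types are ring-rearrangement (ring-opening/ring-closing) metathesis of cyclopentenes, RCM onto silyl enol ethers to give cyclic silyl enol ethers, and RCM closures of bridged bicycles. The six-membered ring is closed in the endocyclic-alkene mode as a three-carbon bridge across the two α-carbons of the cyclopentanone, which requires both arms cis and pseudoaxial. The only new stereocentre, the allyl-bearing quaternary bridgehead, is set by the existing methoxy-bearing stereocentre, because only the diastereotopic arm cis to the enol ether can span the ring. The step needs group selectivity between the two arms and a productive exit from the spirocycle: geometry enforces the first, and reversible ring-opening under ethylene plus the inertness of the hindered trisubstituted silyl enol ether product to retro-metathesis should secure the second. High dilution suppresses cross-metathesis.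

**Step 11**
Reactants: 14 (1S,5R,6S,7R)-1-methoxy-6-methyl-5-(prop-2-en-1-yl)-2-[(triethylsilyl)oxy]-7-(3,4,5-trimethoxyphenyl)bicyclo[3.2.1]oct-2-en-8-one
Product: 16 (1R,5R,6S,7R)-3-hydroxy-1-methoxy-6-methyl-5-(prop-2-en-1-yl)-7-(3,4,5-trimethoxyphenyl)bicyclo[3.2.1]octane-2,8-dione (C3 epimers), via silyloxy epoxide 15 (not isolated)
Conditions: dimethyldioxirane (1.05 equiv), acetone/CH2Cl2, −78 °C; then aq. citric acid, THF, 0 °C
Reagents that add atoms: dimethyldioxirane, CC1(C)OO1
Why: Rubottom oxidation: the electron-rich silyl enol ether should be epoxidised in preference to the terminal allyl group and acid opens the silyloxy oxirane to the α-hydroxy ketone, whose new carbinol configuration is irrelevant because it is oxidised next.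

**Step 12**
Reactants: 16 (1R,5R,6S,7R)-3-hydroxy-1-methoxy-6-methyl-5-(prop-2-en-1-yl)-7-(3,4,5-trimethoxyphenyl)bicyclo[3.2.1]octane-2,8-dione
Product: 17 (1S,5R,6R,7S)-3-hydroxy-5-methoxy-7-methyl-1-(prop-2-en-1-yl)-6-(3,4,5-trimethoxyphenyl)bicyclo[3.2.1]oct-2-ene-4,8-dione
Conditions: Dess–Martin periodinane, CH2Cl2, rt
Reagents that add atoms: none
Why: Dess–Martin oxidation of the acyloin gives the 1,2-diketone, which can enolise only towards the ring CH2 (the other neighbour is quaternary) and should therefore tautomerise to a single diosphenol.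

**Step 13**
Reactants: 17 (1S,5R,6R,7S)-3-hydroxy-5-methoxy-7-methyl-1-(prop-2-en-1-yl)-6-(3,4,5-trimethoxyphenyl)bicyclo[3.2.1]oct-2-ene-4,8-dione
Product: 18 (1S,5R,6R,7S)-3,5-dimethoxy-7-methyl-1-(prop-2-en-1-yl)-6-(3,4,5-trimethoxyphenyl)bicyclo[3.2.1]oct-2-ene-4,8-dione
Conditions: Me2SO4, K2CO3, acetone, rt
Reagents that add atoms: dimethyl sulfate, COS(=O)(=O)OC
Why: O-Methylation of the diosphenol with a hard electrophile and a non-nucleophilic carbonate base should give the α-methoxy enone without nucleophilic attack on the non-enolisable 1,3-diketone.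

**Step 14**
Reactants: 18 (1S,5R,6R,7S)-3,5-dimethoxy-7-methyl-1-(prop-2-en-1-yl)-6-(3,4,5-trimethoxyphenyl)bicyclo[3.2.1]oct-2-ene-4,8-dione
Product: 19 (1S,4R,5S,6R,7S)-4-hydroxy-3,5-dimethoxy-7-methyl-1-(prop-2-en-1-yl)-6-(3,4,5-trimethoxyphenyl)bicyclo[3.2.1]oct-2-en-8-one
Conditions: NaBH4 (1.0 equiv), CeCl3·7H2O, MeOH, −78 °C
Reagents that add atoms: none
Why: Luche 1,2-reduction should attack the enone carbonyl C4 in preference to the bridging C8 carbonyl flanked by two quaternary carbons, and hydride should approach C4 from the exo face (syn to C8) because the endo face is covered by the C6 aryl group, giving the endo (4R) alcohol.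

**Step 15**
Reactants: 19 (1S,4R,5S,6R,7S)-4-hydroxy-3,5-dimethoxy-7-methyl-1-(prop-2-en-1-yl)-6-(3,4,5-trimethoxyphenyl)bicyclo[3.2.1]oct-2-en-8-one
Product: 20 (1S,4R,5S,6R,7S)-4-acetoxy-3,5-dimethoxy-7-methyl-1-(prop-2-en-1-yl)-6-(3,4,5-trimethoxyphenyl)bicyclo[3.2.1]oct-2-en-8-one (CNP0181407.1)
Conditions: Ac2O, DMAP (cat.), pyridine, rt
Reagents that add atoms: acetic anhydride, CC(=O)OC(C)=O
Why: DMAP-catalysed O-acylation of the secondary alcohol proceeds with retention at C4 and completes the target.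

**Compound list**
1 | (R)-4-[(tert-butyldimethylsilyl)oxy]cyclopent-2-en-1-one | O=C1C=C[C@H](O[Si](C)(C)C(C)(C)C)C1 | starting material
2 | (3,4,5-trimethoxyphenyl)magnesium bromide | COc1cc([Mg]Br)cc(OC)c1OC | starting material
3 | (3S,4R)-4-[(tert-butyldimethylsilyl)oxy]-3-(3,4,5-trimethoxyphenyl)cyclopentan-1-one | O=C1C[C@@H](c2cc(OC)c(OC)c(OC)c2)[C@H](O[Si](C)(C)C(C)(C)C)C1 | intermediate
4 | (R)-4-(3,4,5-trimethoxyphenyl)cyclopent-2-en-1-one | O=C1C[C@@H](c2cc(OC)c(OC)c(OC)c2)C=C1 | intermediate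
5 | (R)-2-iodo-4-(3,4,5-trimethoxyphenyl)cyclopent-2-en-1-one | O=C1C[C@@H](c2cc(OC)c(OC)c(OC)c2)C=C1I | intermediate
6 | (R)-2-(prop-2-en-1-yl)-4-(3,4,5-trimethoxyphenyl)cyclopent-2-en-1-one | O=C1C[C@@H](c2cc(OC)c(OC)c(OC)c2)C=C1CC=C | intermediate
7 | lithium (3S,4R)-3-methyl-2-(prop-2-en-1-yl)-4-(3,4,5-trimethoxyphenyl)cyclopent-1-en-1-olate (not isolated) | [Li]OC1=C(CC=C)[C@@H](C)[C@H](c2cc(OC)c(OC)c(OC)c2)C1 | intermediate
8 | (3S,4R)-3-methyl-2,2-di(prop-2-en-1-yl)-4-(3,4,5-trimethoxyphenyl)cyclopentan-1-one | O=C1C[C@@H](c2cc(OC)c(OC)c(OC)c2)[C@H](C)C1(CC=C)CC=C | intermediate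
9 | (3S,4S)-2-acetyl-4-methyl-5,5-di(prop-2-en-1-yl)-3-(3,4,5-trimethoxyphenyl)cyclopentan-1-one (aryl and methyl trans; C2 epimers and enol) | O=C1C(C(C)=O)[C@@H](c2cc(OC)c(OC)c(OC)c2)[C@H](C)C1(CC=C)CC=C | intermediate
10 | (2S,3R,4S)-2-acetyl-2-hydroxy-4-methyl-5,5-di(prop-2-en-1-yl)-3-(3,4,5-trimethoxyphenyl)cyclopentan-1-one (OH trans to aryl) | O=C1[C@@](O)(C(C)=O)[C@@H](c2cc(OC)c(OC)c(OC)c2)[C@H](C)C1(CC=C)CC=C | intermediate
11 | (2S,3R,4S)-2-acetyl-2-methoxy-4-methyl-5,5-di(prop-2-en-1-yl)-3-(3,4,5-trimethoxyphenyl)cyclopentan-1-one | O=C1[C@@](OC)(C(C)=O)[C@@H](c2cc(OC)c(OC)c(OC)c2)[C@H](C)C1(CC=C)CC=C | intermediate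
12 | (2S,3R,4S)-2-methoxy-4-methyl-5,5-di(prop-2-en-1-yl)-2-{1-[(triethylsilyl)oxy]ethenyl}-3-(3,4,5-trimethoxyphenyl)cyclopentan-1-one | O=C1[C@@](OC)(C(=C)O[Si](CC)(CC)CC)[C@@H](c2cc(OC)c(OC)c(OC)c2)[C@H](C)C1(CC=C)CC=C | intermediate
13 | (2S,3R,4S)-2-methoxy-4-methyl-2-{1-[(triethylsilyl)oxy]ethenyl}-3-(3,4,5-trimethoxyphenyl)spiro[4.4]non-7-en-1-one (not isolated) | O=C1[C@@](OC)(C(=C)O[Si](CC)(CC)CC)[C@@H](c2cc(OC)c(OC)c(OC)c2)[C@H](C)C13CC=CC3 | intermediate
14 | (1S,5R,6S,7R)-1-methoxy-6-methyl-5-(prop-2-en-1-yl)-2-[(triethylsilyl)oxy]-7-(3,4,5-trimethoxyphenyl)bicyclo[3.2.1]oct-2-en-8-one | C=CC[C@]12CC=C(O[Si](CC)(CC)CC)[C@](OC)(C1=O)[C@@H](c1cc(OC)c(OC)c(OC)c1)[C@@H]2C | intermediate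
15 | 2,3-epoxide of 14 (silyloxy oxirane, mixture at the oxirane carbons; not isolated) | C=CC[C@]12CC3OC3(O[Si](CC)(CC)CC)[C@](OC)(C1=O)[C@@H](c1cc(OC)c(OC)c(OC)c1)[C@@H]2C | intermediate
16 | (1R,5R,6S,7R)-3-hydroxy-1-methoxy-6-methyl-5-(prop-2-en-1-yl)-7-(3,4,5-trimethoxyphenyl)bicyclo[3.2.1]octane-2,8-dione (C3 epimers) | C=CC[C@]12CC(O)C(=O)[C@](OC)(C1=O)[C@@H](c1cc(OC)c(OC)c(OC)c1)[C@@H]2C | intermediate
17 | (1S,5R,6R,7S)-3-hydroxy-5-methoxy-7-methyl-1-(prop-2-en-1-yl)-6-(3,4,5-trimethoxyphenyl)bicyclo[3.2.1]oct-2-ene-4,8-dione | C=CC[C@]12C=C(O)C(=O)[C@](OC)(C1=O)[C@@H](c1cc(OC)c(OC)c(OC)c1)[C@@H]2C | intermediate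
18 | (1S,5R,6R,7S)-3,5-dimethoxy-7-methyl-1-(prop-2-en-1-yl)-6-(3,4,5-trimethoxyphenyl)bicyclo[3.2.1]oct-2-ene-4,8-dione | C=CC[C@]12C=C(OC)C(=O)[C@](OC)(C1=O)[C@@H](c1cc(OC)c(OC)c(OC)c1)[C@@H]2C | intermediate
19 | (1S,4R,5S,6R,7S)-4-hydroxy-3,5-dimethoxy-7-methyl-1-(prop-2-en-1-yl)-6-(3,4,5-trimethoxyphenyl)bicyclo[3.2.1]oct-2-en-8-one (4-OH endo, cis to aryl) | C=CC[C@]12C=C(OC)[C@@H](O)[C@](OC)(C1=O)[C@@H](c1cc(OC)c(OC)c(OC)c1)[C@@H]2C | intermediate
20 | (1S,4R,5S,6R,7S)-4-acetoxy-3,5-dimethoxy-7-methyl-1-(prop-2-en-1-yl)-6-(3,4,5-trimethoxyphenyl)bicyclo[3.2.1]oct-2-en-8-one (CNP0181407.1) | C=CC[C@]12C=C(OC)[C@@H](OC(C)=O)[C@](OC)(C1=O)[C@@H](c1cc(OC)c(OC)c(OC)c1)[C@@H]2C | target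

Total step count: 15. Longest linear sequence: 15 steps (1 → 20; the route is fully linear).

**Steps most likely to fail**

Step 10 (ring-rearrangement metathesis). The risk is that the catalyst decomposes before the unstrained spirocycle is reopened, or that the hindered enol ether is never engaged, so the material stays at the spirocyclic isomer. The fallback closes the same ring bond by an N-heterocyclic-carbene-catalysed intramolecular crossed benzoin reaction; it sets out from 6 and rejoins the route at 17. Cuprate addition to 6 as in step 5, but trapping with prenyl bromide, should give (2R,3S,4R)-3-methyl-2-(3-methylbut-2-en-1-yl)-2-(prop-2-en-1-yl)-4-(3,4,5-trimethoxyphenyl)cyclopentan-1-one F1, with prenyl entering anti to the methyl group and so on the aryl face. Formylation (HCO2Et, NaH) would give the hydroxymethylene ketone F2. Hydroxylation and O-methylation under the conditions of steps 7 and 8 would give the hydroxy aldehyde F3 and then the methoxy aldehyde F4. Ozonolysis selective for the trisubstituted prenyl alkene (O3, pyridine, CH2Cl2, −78 °C; Me2S) would give the keto dialdehyde F5. A triazolium-derived carbene (Et3N, THF) should then close the ring to the bridged acyloin F6, and Dess–Martin oxidation of F6 gives 17. Both acyloin regioisomers and all carbinol epimers converge on 17.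

Step 8 (O-methylation). The risk is slow alkylation of the hindered tertiary hydroxyl with competing deacetylation (retro-Claisen) or α-ketol shift. The fallback sets out from 9 and comes back at 11, bypassing 10: oxidative α-methoxylation of the 1,3-diketone with an iodine(III) reagent in methanol (PhI(OAc)2, BF3·OEt2, MeOH). Methanol displaces the iodine(III) enolate at carbon and should enter anti to the aryl group, so the C–OMe bond is formed directly (no new compound, F0).

Step 14 (reduction). The risk is competing or over-reduction at the bridging C8 carbonyl. The fallback sets out from 18 and comes back at 20. Exhaustive reduction (excess NaBH4, MeOH, 0 °C) would give the 4,8-diol F7. Selective acetylation of the more accessible C4 hydroxyl (Ac2O 1 equiv, pyridine, 0 °C; the C8 hydroxyl is flanked by two quaternary carbons) would give the hydroxy acetate F8, and Dess–Martin oxidation of the C8 carbinol of F8 gives 20.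

**Further compounds**
F1 | step 10 | (2R,3S,4R)-3-methyl-2-(3-methylbut-2-en-1-yl)-2-(prop-2-en-1-yl)-4-(3,4,5-trimethoxyphenyl)cyclopentan-1-one | O=C1C[C@@H](c2cc(OC)c(OC)c(OC)c2)[C@H](C)[C@@]1(CC=C)CC=C(C)C
F2 | step 10 | 5-(hydroxymethylidene) derivative of F1 (hydroxymethylene ketone) | O=C1C(=CO)[C@@H](c2cc(OC)c(OC)c(OC)c2)[C@H](C)[C@@]1(CC=C)CC=C(C)C
F3 | step 10 | 5-formyl-5-hydroxy ketone (OH trans to aryl) | O=C1[C@@](O)(C=O)[C@@H](c2cc(OC)c(OC)c(OC)c2)[C@H](C)[C@@]1(CC=C)CC=C(C)C
F4 | step 10 | 5-formyl-5-methoxy ketone (OMe trans to aryl) | O=C1[C@@](OC)(C=O)[C@@H](c2cc(OC)c(OC)c(OC)c2)[C@H](C)[C@@]1(CC=C)CC=C(C)C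
F5 | step 10 | keto dialdehyde (2-oxoethyl arm in place of prenyl) | O=C1[C@@](OC)(C=O)[C@@H](c2cc(OC)c(OC)c(OC)c2)[C@H](C)[C@@]1(CC=C)CC=O
F6 | step 10 | 4-hydroxy-5-methoxy-7-methyl-1-(prop-2-en-1-yl)-6-(3,4,5-trimethoxyphenyl)bicyclo[3.2.1]octane-3,8-dione (C4 epimers) | C=CC[C@]12CC(=O)C(O)[C@](OC)(C1=O)[C@@H](c1cc(OC)c(OC)c(OC)c1)[C@@H]2C
F0 | step 8 | none | none
F7 | step 14 | 4,8-diol from 18 (4-OH endo; C8 configuration open) | C=CC[C@]12C=C(OC)[C@@H](O)[C@](OC)(C1O)[C@@H](c1cc(OC)c(OC)c(OC)c1)[C@@H]2C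
F8 | step 14 | 4-acetate of the 4,8-diol (8-hydroxy acetate) | C=CC[C@]12C=C(OC)[C@@H](OC(C)=O)[C@](OC)(C1O)[C@@H](c1cc(OC)c(OC)c(OC)c1)[C@@H]2C
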